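The route disconnects the O1–C2 bond of chroman H, the 2,3-cis flavan unit with a free C3 hydroxyl that sits on C2 of ring B of the benzo[7]annulen-5-one. Its ring oxygen and C3 hydroxyl are read as the two ends of a cis-epoxide opened by a neighbouring phenol. In one acid-catalysed operation the ortho hydroxyl of the phloroglucinol ring attacks the benzylic epoxide carbon with inversion, which closes the pyran 6-endo, sets C2 and releases the C3 hydroxyl. The precursor is the perbenzylated benzotropolone with 3-O-galloyl chroman G on C8 and, on C2, a (2S,3R)-cis-epoxide arm ending in a free ortho phenol. Chroman G comes from (–)-epigallocatechin, condensed oxidatively with 3-bromocatechol.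

Key step: step 12

Assumption: (–)-epigallocatechin and 3,4,5-tris(benzyloxy)benzoic acid are taken as catalogue compounds, so the two stereocentres of chroman G are bought and carried through unchanged.

Step 1
Reactants: 1 2,4,6-trihydroxybenzaldehyde
Product: 2 4,6-bis(benzyloxy)-2-hydroxybenzaldehyde
Conditions: BnBr (2.1 equiv), K2CO3, DMF, rt
Reagents that add atoms: benzyl bromide, BrCc1ccccc1
Why: Williamson etherification should stop at the dibenzyl ether because the last ortho hydroxyl is held in a hydrogen bond to the aldehyde and is the least nucleophilic of the three.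

Step 2
Reactants: 2 4,6-bis(benzyloxy)-2-hydroxybenzaldehyde
Product: 3 4,6-bis(benzyloxy)-2-(triisopropylsilyloxy)benzaldehyde
Conditions: TIPSOTf, 2,6-lutidine, CH2Cl2, 0 °C
Reagents that add atoms: triisopropylsilyl triflate, CC(C)[Si](OS(=O)(=O)C(F)(F)F)(C(C)C)C(C)C
Why: Silylation of a hydrogen-bonded phenol with a silyl triflate and a hindered pyridine base is routine, and the bulky triisopropylsilyl ether should last through steps 3 to 10 yet leave under buffered fluoride in step 11.

Step 3
Reactants: 3 4,6-bis(benzyloxy)-2-(triisopropylsilyloxy)benzaldehyde; 4 ethynylmagnesium bromide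
Product: 5 racemic 1-[4,6-bis(benzyloxy)-2-(triisopropylsilyloxy)phenyl]prop-2-yn-1-ol
Conditions: THF, –78 → –20 °C; then H2O
Reagents that add atoms: none
Why: 1,2-Addition of an alkynyl Grignard reagent to the aldehyde gives the propargylic alcohol, whose carbinol centre forms racemic and is erased in step 4; a cold quench should prevent silyl migration from the phenol oxygen to the alkoxide.

Step 4
Reactants: 5 racemic 1-[4,6-bis(benzyloxy)-2-(triisopropylsilyloxy)phenyl]prop-2-yn-1-ol
Product: 6 [3,5-bis(benzyloxy)-2-(prop-2-yn-1-yl)phenoxy]triisopropylsilane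
Conditions: Et3SiH, TFA, CH2Cl2, –40 °C
Reagents that add atoms: none
Why: Ionic hydrogenation should work because the benzylic propargylic alcohol, flanked by two ortho and one para oxygen donors, ionises readily in acid and the cation takes hydride from the silane at its benzylic carbon.

Step 5
Reactants: 7 (–)-epigallocatechin, (2R,3R); 8 3-bromocatechol (1.5 equiv)
Product: 10 bromobenzotropolone hexol 2-bromo-3,4,6-trihydroxy-8-[(2R,3R)-3,5,7-trihydroxychroman-2-yl]-5H-benzo[7]annulen-5-one, via 3-bromo-1,2-benzoquinone 9 (not isolated)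
Conditions: NaIO4 (about 3.5 equiv, slow addition), acetone/H2O (pH 5 acetate buffer), 0 °C
Reagents that add atoms: none
Why: In this theaflavin-type oxidative benzotropolone condensation periodate turns 8 into quinone 9, the only pyrogallol ring present (ring B of 7) adds to it by conjugate addition and then carbonyl addition, and oxidative loss of one ring carbon as CO2 leaves the benzotropolone; bromine blocks one of the two carbons next to the catechol oxygens, so annulation should occur on the unsubstituted side and place Br on C2, while the stereocentres of 7 are untouched.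

Step 6
Reactants: 10 bromobenzotropolone hexol
Product: 11 pentabenzyl ether 3,4,6-tris(benzyloxy)-8-[(2R,3R)-5,7-bis(benzyloxy)-3-hydroxychroman-2-yl]-2-bromo-5H-benzo[7]annulen-5-one
Conditions: BnBr (5.5 equiv), K2CO3, degassed DMF, Ar, 0 °C → rt
Reagents that add atoms: benzyl bromide, BrCc1ccccc1
Why: Williamson etherification of the five phenolic hydroxyls, the tropolone hydroxyl included, with a carbonate base too weak to deprotonate the secondary C3 alcohol of chroman G, which stays free as in the benzylation of flavan-3-ols; the tropolone is alkylated on O6 because an O5 ether would cost ring B its benzenoid character, and exclusion of air protects the base-sensitive benzotropolone.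

Step 7
Reactants: 11 pentabenzyl ether alcohol; 12 3,4,5-tris(benzyloxy)benzoic acid
Product: 13 octabenzyl bromide (2R,3R)-5,7-bis(benzyloxy)-2-[3,4,6-tris(benzyloxy)-2-bromo-5-oxo-5H-benzo[7]annulen-8-yl]chroman-3-yl 3,4,5-tris(benzyloxy)benzoate
Conditions: DCC, DMAP (cat.), CH2Cl2, 0 °C → rt
Reagents that add atoms: none
Why: Steglich esterification, in which DMAP passes the acyl group of the O-acylisourea of 12 to the secondary C3 hydroxyl of chroman G without touching its C–O bond, so the configuration is retained; this is the usual way to galloylate benzylated epi-flavan-3-ols.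

Step 8
Reactants: 13 octabenzyl bromide; 6 [3,5-bis(benzyloxy)-2-(prop-2-yn-1-yl)phenoxy]triisopropylsilane
Product: 14 C2-alkynyl benzotropolone, i.e. 13 with Br replaced by 3-[2,4-bis(benzyloxy)-6-(triisopropylsilyloxy)phenyl]prop-1-yn-1-yl
Conditions: PdCl2(PPh3)2 (cat.), CuI (cat.), Et3N/THF, degassed, 50 °C
Reagents that add atoms: none
Why: Sonogashira coupling should proceed under mild conditions because the C2–Br bond lies para to the acyl-bearing C4a and is activated for oxidative addition, while the tertiary amine attacks neither the tropolone ether nor the gallate.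

Step 9
Reactants: 14 C2-alkynyl benzotropolone
Product: 15 (Z)-alkene, i.e. 13 with Br replaced by (1Z)-3-[2,4-bis(benzyloxy)-6-(triisopropylsilyloxy)phenyl]prop-1-en-1-yl
Conditions: H2 (1 atm), Pd/CaCO3 poisoned with Pb(OAc)2, quinoline, EtOAc, rt
Reagents that add atoms: none
Why: Lindlar semihydrogenation delivers both hydrogens to one face of the alkyne on the poisoned palladium surface, which should give the Z-alkene and leave the benzyl ethers and the tropolone ring untouched.

Step 10
Reactants: 15 (Z)-alkene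
Product: 16 cis-epoxide silyl ether, i.e. 13 with Br replaced by (2S,3R)-3-[2,4-bis(benzyloxy)-6-(triisopropylsilyloxy)benzyl]oxiran-2-yl
Conditions: (S,S)-[N,N′-bis(3,5-di-tert-butylsalicylidene)-1,2-cyclohexanediaminato]MnCl (cat.), mCPBA, NMO, CH2Cl2, –78 °C
Reagents that add atoms: mCPBA (3-chloroperoxybenzoic acid), O=C(OO)c1cccc(Cl)c1
Why: Jacobsen–Katsuki epoxidation of a cis-disubstituted aryl alkene, in which the chiral salen manganese oxo species transfers oxygen to one alkene face so that the catalyst sets both epoxide carbons; the (S,S)-catalyst is chosen because it gives the (1S,2R)-epoxide from cis-β-methylstyrene and indene, and the peracid/N-oxide protocol at –78 °C avoids hypochlorite, which could chlorinate the phloroglucinol rings.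

Step 11
Reactants: 16 cis-epoxide silyl ether
Product: 17 cis-epoxide with free ortho phenol, i.e. 13 with Br replaced by (2S,3R)-3-[2,4-bis(benzyloxy)-6-hydroxybenzyl]oxiran-2-yl
Conditions: TBAF, AcOH (1:1), THF, 0 °C
Reagents that add atoms: none
Why: Fluoride-induced cleavage of the aryl silyl ether, buffered with acetic acid so that the phenol is released protonated and no phenoxide can open the epoxide in the 5-exo sense or attack the tropolone ether.

Step 12
Reactants: 17 cis-epoxide with free ortho phenol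
Product: 18 decabenzyl ether of the target with free C3 hydroxyl on chroman H, (2R,3R)-5,7-bis(benzyloxy)-2-{3,4,6-tris(benzyloxy)-2-[(2R,3R)-5,7-bis(benzyloxy)-3-hydroxychroman-2-yl]-5-oxo-5H-benzo[7]annulen-8-yl}chroman-3-yl 3,4,5-tris(benzyloxy)benzoate
Conditions: CSA (cat.), CH2Cl2, –20 → 0 °C
Reagents that add atoms: none
Why: The acid hydrogen-bonds to or protonates the epoxide oxygen, and the ortho phenol of the phloroglucinol ring attacks the benzylic carbon from the rear in an SN2-like opening; the closest known reaction type is the acid-promoted epoxide cycloetherification used for chromans and flavan-3-ols. The pyran of chroman H closes in the 6-endo-tet mode, since both epoxide carbons end up inside the new ring. The one new stereocentre, C2 of chroman H, is controlled by the substrate: inversion at the (S)-configured benzylic epoxide carbon gives 2R, and the untouched epoxide carbon becomes the 3R carbinol, so the cis-epoxide is translated into the 2,3-cis chroman. The step needs 6-endo over 5-exo opening and inversion over a free benzylic cation. Benzylic activation of the C–O bond directs the phenol to C2, and the C5 acyl group on C4a, para to the carbon that carries the arm, together with weak acid at low temperature holds back ionisation. The epoxide oxygen is released as the C3 hydroxyl that the target leaves free, so no protecting-group step follows.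

Step 13
Reactants: 18 decabenzyl ether
Product: 19 target, (2R,3R)-2-{3,4,6-trihydroxy-5-oxo-2-[(2R,3R)-3,5,7-trihydroxychroman-2-yl]-5H-benzo[7]annulen-8-yl}-5,7-dihydroxychroman-3-yl 3,4,5-trihydroxybenzoate
Conditions: H2 (1 atm), Pd(OH)2/C, THF/MeOH, rt
Reagents that add atoms: none
Why: Catalytic hydrogenolysis cleaves all ten aryl benzyl ethers, a reaction type that catechin gallates tolerate without cleavage of the chroman C2–O1 bonds, reduction of the tropolone ring or change at any stereocentre.

Compound list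

1 | 2,4,6-trihydroxybenzaldehyde | O=Cc1c(O)cc(O)cc1O | starting material
2 | 4,6-bis(benzyloxy)-2-hydroxybenzaldehyde | O=Cc1c(O)cc(OCc2ccccc2)cc1OCc1ccccc1 | intermediate
3 | 4,6-bis(benzyloxy)-2-(triisopropylsilyloxy)benzaldehyde | O=Cc1c(O[Si](C(C)C)(C(C)C)C(C)C)cc(OCc2ccccc2)cc1OCc1ccccc1 | intermediate
4 | ethynylmagnesium bromide | C#C[Mg]Br | starting material
5 | racemic 1-[4,6-bis(benzyloxy)-2-(triisopropylsilyloxy)phenyl]prop-2-yn-1-ol | C#CC(O)c1c(O[Si](C(C)C)(C(C)C)C(C)C)cc(OCc2ccccc2)cc1OCc1ccccc1 | intermediate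
6 | [3,5-bis(benzyloxy)-2-(prop-2-yn-1-yl)phenoxy]triisopropylsilane | C#CCc1c(O[Si](C(C)C)(C(C)C)C(C)C)cc(OCc2ccccc2)cc1OCc1ccccc1 | intermediate
7 | (–)-epigallocatechin, (2R,3R)-2-(3,4,5-trihydroxyphenyl)chroman-3,5,7-triol | O[C@@H]1Cc2c(O)cc(O)cc2O[C@@H]1c1cc(O)c(O)c(O)c1 | starting material
8 | 3-bromocatechol (3-bromobenzene-1,2-diol) | Oc1cccc(Br)c1O | starting material
9 | 3-bromo-1,2-benzoquinone | O=C1C=CC=C(Br)C1=O | intermediate
10 | 2-bromo-3,4,6-trihydroxy-8-[(2R,3R)-3,5,7-trihydroxychroman-2-yl]-5H-benzo[7]annulen-5-one | c1([C@H]5Oc6cc(O)cc(O)c6C[C@H]5O)cc(O)c(=O)c2c(O)c(O)c(Br)cc2c1 | intermediate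
11 | 3,4,6-tris(benzyloxy)-8-[(2R,3R)-5,7-bis(benzyloxy)-3-hydroxychroman-2-yl]-2-bromo-5H-benzo[7]annulen-5-one | c1([C@H]5Oc6cc(OCc9ccccc9)cc(OCc9ccccc9)c6C[C@H]5O)cc(OCc9ccccc9)c(=O)c2c(OCc9ccccc9)c(OCc9ccccc9)c(Br)cc2c1 | intermediate
12 | 3,4,5-tris(benzyloxy)benzoic acid | OC(=O)c1cc(OCc2ccccc2)c(OCc2ccccc2)c(OCc2ccccc2)c1 | starting material
13 | (2R,3R)-5,7-bis(benzyloxy)-2-[3,4,6-tris(benzyloxy)-2-bromo-5-oxo-5H-benzo[7]annulen-8-yl]chroman-3-yl 3,4,5-tris(benzyloxy)benzoate | c1([C@H]5Oc6cc(OCc9ccccc9)cc(OCc9ccccc9)c6C[C@H]5OC(=O)c8cc(OCc9ccccc9)c(OCc9ccccc9)c(OCc9ccccc9)c8)cc(OCc9ccccc9)c(=O)c2c(OCc9ccccc9)c(OCc9ccccc9)c(Br)cc2c1 | intermediate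
14 | (2R,3R)-5,7-bis(benzyloxy)-2-[3,4,6-tris(benzyloxy)-2-{3-[2,4-bis(benzyloxy)-6-(triisopropylsilyloxy)phenyl]prop-1-yn-1-yl}-5-oxo-5H-benzo[7]annulen-8-yl]chroman-3-yl 3,4,5-tris(benzyloxy)benzoate | c1([C@H]5Oc6cc(OCc9ccccc9)cc(OCc9ccccc9)c6C[C@H]5OC(=O)c8cc(OCc9ccccc9)c(OCc9ccccc9)c(OCc9ccccc9)c8)cc(OCc9ccccc9)c(=O)c2c(OCc9ccccc9)c(OCc9ccccc9)c(C#CCc4c(OCc9ccccc9)cc(OCc9ccccc9)cc4O[Si](C(C)C)(C(C)C)C(C)C)cc2c1 | intermediate
15 | (2R,3R)-5,7-bis(benzyloxy)-2-[3,4,6-tris(benzyloxy)-2-{(1Z)-3-[2,4-bis(benzyloxy)-6-(triisopropylsilyloxy)phenyl]prop-1-en-1-yl}-5-oxo-5H-benzo[7]annulen-8-yl]chroman-3-yl 3,4,5-tris(benzyloxy)benzoate | c1([C@H]5Oc6cc(OCc9ccccc9)cc(OCc9ccccc9)c6C[C@H]5OC(=O)c8cc(OCc9ccccc9)c(OCc9ccccc9)c(OCc9ccccc9)c8)cc(OCc9ccccc9)c(=O)c2c(OCc9ccccc9)c(OCc9ccccc9)c(/C=C\Cc4c(OCc9ccccc9)cc(OCc9ccccc9)cc4O[Si](C(C)C)(C(C)C)C(C)C)cc2c1 | intermediate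
16 | (2R,3R)-5,7-bis(benzyloxy)-2-[3,4,6-tris(benzyloxy)-2-{(2S,3R)-3-[2,4-bis(benzyloxy)-6-(triisopropylsilyloxy)benzyl]oxiran-2-yl}-5-oxo-5H-benzo[7]annulen-8-yl]chroman-3-yl 3,4,5-tris(benzyloxy)benzoate | c1([C@H]5Oc6cc(OCc9ccccc9)cc(OCc9ccccc9)c6C[C@H]5OC(=O)c8cc(OCc9ccccc9)c(OCc9ccccc9)c(OCc9ccccc9)c8)cc(OCc9ccccc9)c(=O)c2c(OCc9ccccc9)c(OCc9ccccc9)c([C@@H]3O[C@@H]3Cc4c(OCc9ccccc9)cc(OCc9ccccc9)cc4O[Si](C(C)C)(C(C)C)C(C)C)cc2c1 | intermediate
17 | (2R,3R)-5,7-bis(benzyloxy)-2-[3,4,6-tris(benzyloxy)-2-{(2S,3R)-3-[2,4-bis(benzyloxy)-6-hydroxybenzyl]oxiran-2-yl}-5-oxo-5H-benzo[7]annulen-8-yl]chroman-3-yl 3,4,5-tris(benzyloxy)benzoate (key-step precursor) | c1([C@H]5Oc6cc(OCc9ccccc9)cc(OCc9ccccc9)c6C[C@H]5OC(=O)c8cc(OCc9ccccc9)c(OCc9ccccc9)c(OCc9ccccc9)c8)cc(OCc9ccccc9)c(=O)c2c(OCc9ccccc9)c(OCc9ccccc9)c([C@@H]3O[C@@H]3Cc4c(OCc9ccccc9)cc(OCc9ccccc9)cc4O)cc2c1 | intermediate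
18 | (2R,3R)-5,7-bis(benzyloxy)-2-{3,4,6-tris(benzyloxy)-2-[(2R,3R)-5,7-bis(benzyloxy)-3-hydroxychroman-2-yl]-5-oxo-5H-benzo[7]annulen-8-yl}chroman-3-yl 3,4,5-tris(benzyloxy)benzoate (key-step product) | c1([C@H]5Oc6cc(OCc9ccccc9)cc(OCc9ccccc9)c6C[C@H]5OC(=O)c8cc(OCc9ccccc9)c(OCc9ccccc9)c(OCc9ccccc9)c8)cc(OCc9ccccc9)c(=O)c2c(OCc9ccccc9)c(OCc9ccccc9)c([C@H]3Oc4cc(OCc9ccccc9)cc(OCc9ccccc9)c4C[C@H]3O)cc2c1 | intermediate
19 | (2R,3R)-2-{3,4,6-trihydroxy-5-oxo-2-[(2R,3R)-3,5,7-trihydroxychroman-2-yl]-5H-benzo[7]annulen-8-yl}-5,7-dihydroxychroman-3-yl 3,4,5-trihydroxybenzoate | O=C(O[C@@H]1Cc2c(O)cc(O)cc2O[C@@H]1c1cc(O)c(=O)c2c(O)c(O)c([C@H]3Oc4cc(O)cc(O)c4C[C@H]3O)cc2c1)c1cc(O)c(O)c(O)c1 | target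

Total step count: 13. Longest linear sequence: 10 steps (steps 1 to 4, then 8 to 13).

Steps most likely to fail

Step 12. The protonated epoxide may ionise to a benzylic cation, helped by the benzyloxy group on C3 of ring B. That would erase the inversion and give the 2,3-trans chroman. The phenol may also attack the other epoxide carbon and close a dihydrobenzofuran. The fallback closes the ring by redox condensation on a diol in place of acid activation of an epoxide. It sets out from Z-alkene 15. Syn-dihydroxylation (K2OsO2(OH)4 cat., NMO, acetone/H2O, with (DHQD)2PHAL or its DHQ counterpart to bias the face) should give the (1S,2R)-diol silyl ether F1; the two syn-diols are diastereomers and would be separated. TBAF/AcOH should then free the phenol to give the triol F2. Mitsunobu cyclodehydration (PPh3, DIAD, THF, 0 °C), a known way from 1-aryl-3-(2-hydroxyaryl)propane-1,2-diols to flavan-3-ols, should let the phenol displace the activated benzylic hydroxyl with inversion and come back to the route at 18.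

Step 10. Oxygen transfer from the manganese oxo species is stepwise, so rotation about the former double bond before ring closure may leak trans-epoxide. The hindered aryl group with its ortho benzyloxy substituent may also weaken facial discrimination. The fallback is a concerted dioxirane oxygen transfer, the Shi epoxidation for cis-alkenes. The glucose-derived oxazolidinone ketone of the enantiomeric series that delivers the (2S,3R)-epoxide would be used with KHSO5 (as 2KHSO5·KHSO4·K2SO4) and K2CO3 in DME/aqueous buffer at 0 °C. It sets out from 15 and comes back at 16; being concerted, it cannot scramble the cis geometry. No new compound arises (F0).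

Step 5. Periodate may oxidise the pyrogallol ring of 7 as fast as it forms quinone 9, so that self-coupling of 7 and over-oxidation of 10 compete with the crossed condensation. Addition of the pyrogallol ring next to, or at, the bromine-bearing carbon of 9 would also divert material. The fallback keeps the external oxidant away from 7 by making the quinone first. It sets out from 7 and 8: 8 is oxidised with o-chloranil in Et2O at –20 °C to quinone 9. This solution (about 3 equiv, serving as electrophile and as the only oxidant) is added slowly to 7 in acetone/pH 5 buffer at 0 °C, which should come back to the route at 10. No new compound arises (F0).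

Further compounds

F1 | step 12 | (2R,3R)-5,7-bis(benzyloxy)-2-[3,4,6-tris(benzyloxy)-2-{(1S,2R)-1,2-dihydroxy-3-[2,4-bis(benzyloxy)-6-(triisopropylsilyloxy)phenyl]propyl}-5-oxo-5H-benzo[7]annulen-8-yl]chroman-3-yl 3,4,5-tris(benzyloxy)benzoate | c1([C@H]5Oc6cc(OCc9ccccc9)cc(OCc9ccccc9)c6C[C@H]5OC(=O)c8cc(OCc9ccccc9)c(OCc9ccccc9)c(OCc9ccccc9)c8)cc(OCc9ccccc9)c(=O)c2c(OCc9ccccc9)c(OCc9ccccc9)c([C@H](O)[C@H](O)Cc4c(OCc9ccccc9)cc(OCc9ccccc9)cc4O[Si](C(C)C)(C(C)C)C(C)C)cc2c1
F2 | step 12 | (2R,3R)-5,7-bis(benzyloxy)-2-[3,4,6-tris(benzyloxy)-2-{(1S,2R)-1,2-dihydroxy-3-[2,4-bis(benzyloxy)-6-hydroxyphenyl]propyl}-5-oxo-5H-benzo[7]annulen-8-yl]chroman-3-yl 3,4,5-tris(benzyloxy)benzoate | c1([C@H]5Oc6cc(OCc9ccccc9)cc(OCc9ccccc9)c6C[C@H]5OC(=O)c8cc(OCc9ccccc9)c(OCc9ccccc9)c(OCc9ccccc9)c8)cc(OCc9ccccc9)c(=O)c2c(OCc9ccccc9)c(OCc9ccccc9)c([C@H](O)[C@H](O)Cc4c(OCc9ccccc9)cc(OCc9ccccc9)cc4O)cc2c1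
F0 | step 10 | none | none
F0 | step 5 | none | none
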